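**Strategy.** The route rests on cutting the C4–C4a bond of ring C. In ring A, O1 on C8a sits between the prenylated C8 and the unsubstituted C4a, and C4a is ortho to O1 and O5 and para to O7. An acyl carbon hung from O1 through C2 and C3 can therefore bond only to C4a. The key step, an intramolecular Friedel–Crafts acylation, closes ring C in one operation and leaves both stereocentres untouched. Its precursor is a (2R,3R)-3-aryl-3-aryloxy-2-silyloxypropanoic acid, assembled by opening a (2R,3S)-trans-glycidate (B ring, geranyl in place) with inversion, using the bis-MOM ether of 2-prenylphloroglucinol.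

Key step: step 10

**Remarks on the chemistry**
- Precursor design: O3 is carried as a TBS ether, not an acetal. An α-(alkoxymethoxy)acyl electrophile can close onto its own acetal oxygen to a 1,3-dioxolan-4-one (as N-alkoxycarbonyl amino acid chlorides give N-carboxyanhydrides) and decarbonylates more easily. A silyl ether does neither and still falls in the final acid methanolysis.
- The B ring starts from 4-iodophenol: the para position is blocked for the C-geranylation, and the iodide gives the cinnamate directly by Heck coupling.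
- The enantiomer of the biphenyldiol ligand that gives the (2R,3S)-epoxide is used in step 6.
- Phenoxides and carboxylates formed by simple deprotonation are treated as forms of the numbered compound and carry no number of their own.

**Route**

Step 1
Reactants: 1 phloroglucinol
Product: 2 3,5-bis(methoxymethoxy)phenol
Conditions: MOMCl (2.0 equiv), iPr2NEt (2.4 equiv), DMF/CH2Cl2, 0 °C → rt
Reagents that add atoms: chloromethyl methyl ether, COCCl
Why: Williamson-type O-alkylation of the phenol by the chloromethyl ether; the three hydroxyls are equivalent, so only one bis-ether can form and it should separate from the mono- and tris-ethers by chromatography.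

Step 2
Reactants: 2 3,5-bis(methoxymethoxy)phenol; 3 prenyl bromide
Product: 4 3,5-bis(methoxymethoxy)-2-(3-methylbut-2-en-1-yl)phenol
Conditions: NaH (1.05 equiv), toluene, 0 °C; then 3 (1.0 equiv), rt
Reagents that add atoms: none
Why: C-allylation of a sodium phenoxide as a contact ion pair in a non-polar solvent should go ortho to the O–Na (C2 and C6 are equivalent), which puts prenyl next to the single free hydroxyl; O-prenyl and para-alkylated material should be minor and separable.

Step 3
Reactants: 5 4-iodophenol; 6 geranyl bromide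
Product: 7 2-[(2E)-3,7-dimethylocta-2,6-dien-1-yl]-4-iodophenol
Conditions: NaH (1.0 equiv), toluene, 0 °C; then 6 (0.8 equiv), rt
Reagents that add atoms: none
Why: The same ortho-selective phenoxide C-allylation, with the para position blocked by iodine and a deficit of bromide to limit double alkylation; SN2 attack at the primary allylic carbon keeps the E-alkene.

Step 4
Reactants: 7 2-geranyl-4-iodophenol
Product: 8 2-[(2E)-3,7-dimethylocta-2,6-dien-1-yl]-4-iodo-1-(methoxymethoxy)benzene
Conditions: MOMCl (1.3 equiv), iPr2NEt (1.6 equiv), CH2Cl2, 0 °C → rt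
Reagents that add atoms: chloromethyl methyl ether, COCCl
Why: Standard MOM protection of a phenol (O-alkylation by an α-chloro ether) under conditions that leave the aryl iodide and the alkenes alone.

Step 5
Reactants: 8 2-geranyl-4-iodo-1-(methoxymethoxy)benzene; 9 methyl acrylate
Product: 10 methyl (2E)-3-{3-[(2E)-3,7-dimethylocta-2,6-dien-1-yl]-4-(methoxymethoxy)phenyl}prop-2-enoate
Conditions: Pd(OAc)2 (5 mol %), P(o-tol)3 (10 mol %), Et3N (2 equiv), DMF, 80 °C
Reagents that add atoms: none
Why: Mizoroki–Heck coupling of an aryl iodide with an acrylate gives the E-cinnamate by syn insertion and syn β-hydride elimination; the isolated trisubstituted alkenes of the geranyl chain do not insert.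

Step 6
Reactants: 10 methyl (2E)-3-[3-geranyl-4-(methoxymethoxy)phenyl]prop-2-enoate
Product: 11 methyl (2R,3S)-3-{3-[(2E)-3,7-dimethylocta-2,6-dien-1-yl]-4-(methoxymethoxy)phenyl}oxirane-2-carboxylate (trans)
Conditions: Y(OiPr)3 (5 mol %), 6,6′-[oxybis(ethane-2,1-diyloxy)]biphenyl-2,2′-diol (5 mol %, whichever enantiomer leads to (2R,3S)-11), Ph3As=O (5 mol %), TBHP in decane (1.5 equiv), MS 4 Å, THF, rt
Reagents that add atoms: tert-butyl hydroperoxide, CC(C)(C)OO
Why: Catalytic asymmetric nucleophilic epoxidation (Weitz–Scheffer type) of a β-aryl enoate by a chiral yttrium peroxide touches only the electron-poor alkene; the chiral yttrium–biphenyldiol complex selects the enone face and sets C2 (R) and C3 (S) together, trans as dictated by the E-alkene.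

Step 7
Reactants: 11 methyl (2R,3S)-3-aryl-oxirane-2-carboxylate; 4 3,5-bis(methoxymethoxy)-2-prenylphenol
Product: 12 methyl (2R,3R)-3-[3,5-bis(methoxymethoxy)-2-(3-methylbut-2-en-1-yl)phenoxy]-3-{3-[(2E)-3,7-dimethylocta-2,6-dien-1-yl]-4-(methoxymethoxy)phenyl}-2-hydroxypropanoate (erythro)
Conditions: 4 (1.3 equiv), Cs2CO3 (0.2 equiv), DMF, 50 °C
Reagents that add atoms: none
Why: Base-mediated SN2 opening of the glycidic ester by the phenoxide at the benzylic carbon, with no Lewis acid present, should invert C3 (S to R) and leave C2 untouched; the alkoxide formed is reprotonated by phenol 4, so the base stays catalytic.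

Step 8
Reactants: 12 methyl (2R,3R)-3-aryl-3-aryloxy-2-hydroxypropanoate
Product: 13 (2R,3R)-3-[3,5-bis(methoxymethoxy)-2-prenylphenoxy]-3-[3-geranyl-4-(methoxymethoxy)phenyl]-2-hydroxypropanoic acid
Conditions: LiOH·H2O (2 equiv), THF/H2O (3:1), 0 °C; then 0.5 M HCl to pH 4, 0 °C
Reagents that add atoms: lithium hydroxide, [Li+].[OH-]
Why: Saponification (BAc2) of an unhindered α-hydroxy methyl ester is fast at 0 °C, and it is done before silylation because the α-alkoxide and the carboxylate resist enolisation, so neither epimerisation at C2 nor β-elimination of the aryloxide should compete.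

Step 9
Reactants: 13 (2R,3R)-3-aryl-3-aryloxy-2-hydroxypropanoic acid
Product: 15 (2R,3R)-3-[3,5-bis(methoxymethoxy)-2-prenylphenoxy]-2-[(tert-butyldimethylsilyl)oxy]-3-[3-geranyl-4-(methoxymethoxy)phenyl]propanoic acid, via bis-silyl derivative 14 (not isolated)
Conditions: TBSCl (3 equiv), imidazole (6 equiv), DMAP (cat.), DMF, 35 °C; then AcOH/THF/H2O (1:3:1), rt
Reagents that add atoms: tert-butyldimethylsilyl chloride, CC(C)(C)[Si](C)(C)Cl
Why: Silylation of both the hydroxyl and the carboxyl group, followed by selective hydrolysis of the far more labile silyl ester, leaves the secondary silyl ether and the free acid without touching a stereocentre or the aryl MOM ethers.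

Step 10
Reactants: 15 (2R,3R)-3-aryl-3-aryloxy-2-(silyloxy)propanoic acid
Product: 17 (2R,3R)-3-[(tert-butyldimethylsilyl)oxy]-2-{3-[(2E)-3,7-dimethylocta-2,6-dien-1-yl]-4-(methoxymethoxy)phenyl}-5,7-bis(methoxymethoxy)-8-(3-methylbut-2-en-1-yl)-2,3-dihydro-4H-chromen-4-one, via mixed trifluoroacetic anhydride 16 (not isolated)
Conditions: TFAA (1.3 equiv), 2,6-di-tert-butyl-4-methylpyridine (3 equiv), CH2Cl2 (0.01 M), −30 → 0 °C
Reagents that add atoms: none
Why: Trifluoroacetic anhydride converts the acid into mixed anhydride 16, whose acyl carbon is attacked by C4a of ring A to give a Wheland intermediate that loses its proton to the hindered pyridine; this is an intramolecular Friedel–Crafts acylation, the usual closure of 3-aryloxypropanoic acids to chroman-4-ones. Ring C forms as a six-membered ring by 6-exo-trig attack on the acyl carbon, with the B-ring aryl and the silyloxy group able to sit trans-diequatorial in the transition state. No stereocentre is created; C2 and C3 are spectators set in steps 6 and 7, and the weak, hindered base should neither enolise the anhydride nor expel the β-aryloxide. Regioselectivity comes from the substrate: of the two carbons ortho to O1, C8 carries prenyl, so the O1–C2–C3 tether reaches only C4a, which is activated by O1 and O5 (ortho) and O7 (para), while C6 is out of reach, the ring-B carbons are meta to O4′ and would give an indanone, and the alkenes could close only eight-membered or larger rings. Chemoselectivity rests on this high nucleophilicity, which should let the anhydride react without a Lewis acid, and on the buffer, which traps trifluoroacetic acid before it can add to the prenyl and geranyl alkenes or cleave the MOM ethers.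

Step 11
Reactants: 17 (2R,3R)-3-(silyloxy)-5,7,4′-tris(methoxymethoxy)-8-prenyl-3′-geranylflavanone
Product: 18 Sanggenol C, (2R,3R)-2-{3-[(2E)-3,7-dimethylocta-2,6-dien-1-yl]-4-hydroxyphenyl}-3,5,7-trihydroxy-8-(3-methylbut-2-en-1-yl)-2,3-dihydro-4H-chromen-4-one
Conditions: HCl (ca. 1 M) in MeOH/THF, 0 → 40 °C, stopped at full conversion; NaHCO3
Reagents that add atoms: none
Why: Acid-catalysed transacetalisation of the three aryl MOM ethers and methanolysis of the silyl ether should occur in one operation; the trans (2R,3R) dihydroflavonol is the thermodynamic isomer, and a short, mild exposure limits cyclisation of the prenyl and geranyl chains onto the adjacent phenols.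

**Compound list**

1 | phloroglucinol | Oc1cc(O)cc(O)c1 | starting material
2 | 3,5-bis(methoxymethoxy)phenol | COCOc1cc(O)cc(OCOC)c1 | intermediate
3 | prenyl bromide (1-bromo-3-methylbut-2-ene) | CC(C)=CCBr | starting material
4 | 3,5-bis(methoxymethoxy)-2-(3-methylbut-2-en-1-yl)phenol | CC(C)=CCc1c(O)cc(OCOC)cc1OCOC | intermediate
5 | 4-iodophenol | Oc1ccc(I)cc1 | starting material
6 | geranyl bromide | CC(C)=CCC/C(C)=C/CBr | starting material
7 | 2-[(2E)-3,7-dimethylocta-2,6-dien-1-yl]-4-iodophenol | CC(C)=CCC/C(C)=C/Cc1cc(I)ccc1O | intermediate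
8 | 2-[(2E)-3,7-dimethylocta-2,6-dien-1-yl]-4-iodo-1-(methoxymethoxy)benzene | CC(C)=CCC/C(C)=C/Cc1cc(I)ccc1OCOC | intermediate
9 | methyl acrylate | C=CC(=O)OC | starting material
10 | methyl (2E)-3-[3-geranyl-4-(methoxymethoxy)phenyl]prop-2-enoate | CC(C)=CCC/C(C)=C/Cc1cc(/C=C/C(=O)OC)ccc1OCOC | intermediate
11 | methyl (2R,3S)-3-[3-geranyl-4-(methoxymethoxy)phenyl]oxirane-2-carboxylate | CC(C)=CCC/C(C)=C/Cc1cc([C@@H]2O[C@H]2C(=O)OC)ccc1OCOC | intermediate
12 | methyl (2R,3R)-3-[3,5-bis(methoxymethoxy)-2-prenylphenoxy]-3-[3-geranyl-4-(methoxymethoxy)phenyl]-2-hydroxypropanoate | CC(C)=CCC/C(C)=C/Cc1cc([C@@H](Oc2cc(OCOC)cc(OCOC)c2CC=C(C)C)[C@@H](O)C(=O)OC)ccc1OCOC | intermediate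
13 | (2R,3R)-3-[3,5-bis(methoxymethoxy)-2-prenylphenoxy]-3-[3-geranyl-4-(methoxymethoxy)phenyl]-2-hydroxypropanoic acid | CC(C)=CCC/C(C)=C/Cc1cc([C@@H](Oc2cc(OCOC)cc(OCOC)c2CC=C(C)C)[C@@H](O)C(=O)O)ccc1OCOC | intermediate
14 | tert-butyldimethylsilyl (2R,3R)-3-aryl-3-aryloxy-2-[(tert-butyldimethylsilyl)oxy]propanoate (bis-silyl derivative of 13) | CC(C)=CCC/C(C)=C/Cc1cc([C@@H](Oc2cc(OCOC)cc(OCOC)c2CC=C(C)C)[C@@H](O[Si](C)(C)C(C)(C)C)C(=O)O[Si](C)(C)C(C)(C)C)ccc1OCOC | intermediate
15 | (2R,3R)-3-[3,5-bis(methoxymethoxy)-2-prenylphenoxy]-2-[(tert-butyldimethylsilyl)oxy]-3-[3-geranyl-4-(methoxymethoxy)phenyl]propanoic acid | CC(C)=CCC/C(C)=C/Cc1cc([C@@H](Oc2cc(OCOC)cc(OCOC)c2CC=C(C)C)[C@@H](O[Si](C)(C)C(C)(C)C)C(=O)O)ccc1OCOC | intermediate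
16 | mixed anhydride of 15 with trifluoroacetic acid | CC(C)=CCC/C(C)=C/Cc1cc([C@@H](Oc2cc(OCOC)cc(OCOC)c2CC=C(C)C)[C@@H](O[Si](C)(C)C(C)(C)C)C(=O)OC(=O)C(F)(F)F)ccc1OCOC | intermediate
17 | (2R,3R)-3-[(tert-butyldimethylsilyl)oxy]-2-[3-geranyl-4-(methoxymethoxy)phenyl]-5,7-bis(methoxymethoxy)-8-prenyl-2,3-dihydro-4H-chromen-4-one | CC(C)=CCC/C(C)=C/Cc1cc([C@H]2Oc3c(CC=C(C)C)c(OCOC)cc(OCOC)c3C(=O)[C@@H]2O[Si](C)(C)C(C)(C)C)ccc1OCOC | intermediate
18 | Sanggenol C | CC(C)=CCC/C(C)=C/Cc1cc([C@H]2Oc3c(CC=C(C)C)c(O)cc(O)c3C(=O)[C@@H]2O)ccc1O | target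

**Step count.** Total: 11 steps. Longest linear sequence: 9 steps (steps 3 to 11, from 4-iodophenol).

**Steps most likely to fail**

1. Step 10. Under the buffer the acylation may be slow enough for the activated acid to break down (loss of the β-aryloxide, decarbonylation); with less buffer, acid may add to the alkenes and cleave the acetals. The fallback closes ring C through the O1–C2 bond instead; it sets out from phenol 4 and aryl iodide 8 and comes back at target 18. Iodide 8 would be converted by iodine–magnesium exchange (iPrMgCl·LiCl, THF, −20 °C) and DMF into 3-geranyl-4-(methoxymethoxy)benzaldehyde F1. The bromomagnesium phenoxide of 4 (EtMgBr, toluene) would be acetylated with acetyl chloride at its only free ortho carbon to give 1-[2-hydroxy-4,6-bis(methoxymethoxy)-3-prenylphenyl]ethanone F2, and the chelated hydroxyl allylated (allyl bromide, K2CO3, DMF) to give allyl ether F3. Claisen–Schmidt condensation of F3 with F1 (KOH, EtOH) should give the E-chalcone F4. Juliá–Colonna epoxidation (poly-L-leucine, urea–H2O2, DBU, THF), a nucleophilic oxidation that spares isolated alkenes, should give the (2R,3S)-epoxy ketone F5. Pd(PPh3)4 and morpholine would remove the allyl group to give the 2′-hydroxy epoxy ketone F6. In methanolic HCl the freed phenol, the only one beside the prenyl group, should open the epoxide at the benzylic carbon in a 6-endo closure while the MOM ethers fall, giving 18; the α-carbon keeps its configuration and the trans ring is the thermodynamic one.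

2. Step 7. Direct displacement at C3 may be outrun by ionisation of the p-alkoxybenzylic C–O bond (loss of inversion), by acyl transfer from the ester to the phenoxide, or the hindered phenoxide may simply attack too slowly. The fallback removes the ester before the opening; it sets out from glycidate 11 and phenol 4 and comes back at hydroxy acid 13. NaBH4 (MeOH/THF, 0 °C) should reduce 11 to {(2S,3S)-3-[3-geranyl-4-(methoxymethoxy)phenyl]oxiran-2-yl}methanol F7, which has neither an acyl group nor an acidic α-hydrogen. The sodium phenoxide of 4 (NaOH, H2O/dioxane, 70 °C) should open F7 at the benzylic carbon with inversion to give the (2S,3R)-3-aryloxy-3-arylpropane-1,2-diol F8. TEMPO (cat.) with PhI(OAc)2 in MeCN/H2O should then oxidise only the primary alcohol to the carboxylic acid, giving 13.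

3. Step 6. Conjugate addition of the metal peroxide to an electron-rich cinnamate may be slow, and facial selectivity may drop with the bulky meta substituent. The fallback replaces asymmetric catalysis by a Darzens condensation and an enzymatic resolution; it sets out from aryl iodide 8 and comes back at glycidate 11. Aldehyde F1, made from 8 as in the first fallback, would be condensed with methyl chloroacetate (NaOMe, MeOH, −10 °C → rt) to give the racemic trans-glycidate F9. A lipase of the kind used to resolve trans-3-arylglycidic esters (toluene/phosphate buffer) would hydrolyse the (2S,3R)-ester and leave (2R,3S)-11.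

**Further compounds**

F1 | step 10 | 3-[(2E)-3,7-dimethylocta-2,6-dien-1-yl]-4-(methoxymethoxy)benzaldehyde | CC(C)=CCC/C(C)=C/Cc1cc(C=O)ccc1OCOC
F2 | step 10 | 1-[2-hydroxy-4,6-bis(methoxymethoxy)-3-(3-methylbut-2-en-1-yl)phenyl]ethanone | CC(=O)c1c(O)c(CC=C(C)C)c(OCOC)cc1OCOC
F3 | step 10 | 1-[2-(allyloxy)-4,6-bis(methoxymethoxy)-3-(3-methylbut-2-en-1-yl)phenyl]ethanone | CC(=O)c1c(OCC=C)c(CC=C(C)C)c(OCOC)cc1OCOC
F4 | step 10 | (2E)-1-[2-(allyloxy)-4,6-bis(methoxymethoxy)-3-prenylphenyl]-3-[3-geranyl-4-(methoxymethoxy)phenyl]prop-2-en-1-one | CC(C)=CCC/C(C)=C/Cc1cc(/C=C/C(=O)c2c(OCC=C)c(CC=C(C)C)c(OCOC)cc2OCOC)ccc1OCOC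
F5 | step 10 | [2-(allyloxy)-4,6-bis(methoxymethoxy)-3-prenylphenyl]{(2R,3S)-3-[3-geranyl-4-(methoxymethoxy)phenyl]oxiran-2-yl}methanone | CC(C)=CCC/C(C)=C/Cc1cc([C@@H]2O[C@H]2C(=O)c3c(OCC=C)c(CC=C(C)C)c(OCOC)cc3OCOC)ccc1OCOC
F6 | step 10 | [2-hydroxy-4,6-bis(methoxymethoxy)-3-prenylphenyl]{(2R,3S)-3-[3-geranyl-4-(methoxymethoxy)phenyl]oxiran-2-yl}methanone | CC(C)=CCC/C(C)=C/Cc1cc([C@@H]2O[C@H]2C(=O)c3c(O)c(CC=C(C)C)c(OCOC)cc3OCOC)ccc1OCOC
F7 | step 7 | {(2S,3S)-3-[3-geranyl-4-(methoxymethoxy)phenyl]oxiran-2-yl}methanol | CC(C)=CCC/C(C)=C/Cc1cc([C@@H]2O[C@H]2CO)ccc1OCOC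
F8 | step 7 | (2S,3R)-3-[3,5-bis(methoxymethoxy)-2-prenylphenoxy]-3-[3-geranyl-4-(methoxymethoxy)phenyl]propane-1,2-diol | CC(C)=CCC/C(C)=C/Cc1cc([C@@H](Oc2cc(OCOC)cc(OCOC)c2CC=C(C)C)[C@@H](O)CO)ccc1OCOC
F9 | step 6 | racemic methyl trans-3-[3-geranyl-4-(methoxymethoxy)phenyl]oxirane-2-carboxylate (1:1 mixture of 2R,3S and 2S,3R) | CC(C)=CCC/C(C)=C/Cc1cc([C@@H]2O[C@H]2C(=O)OC)ccc1OCOC.CC(C)=CCC/C(C)=C/Cc1cc([C@H]2O[C@@H]2C(=O)OC)ccc1OCOC
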